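the same everywhere: starting material 20 mM; free catalyst 2.5 mol%

| flask | second substrate | reagent | remark | time |
|---|---|---|---|---|
| north-west | 0.23 equiv | 1.8 equiv | run made earlier |  |
| north | 1.9 equiv | 1.8 equiv | run made earlier |  |
| oak | 0.200 equiv | 1.80 equiv |  | 6.0 min |
| cedar | 0.300 equiv | 1.80 equiv |  | 6.0 min |
| birch | 0.500 equiv | 1.80 equiv |  | 6.0 min |
| maple | 0.800 equiv | 1.80 equiv |  | 6.0 min |
| alder | 1.20 equiv | 1.80 equiv |  | 6.0 min |

- north-west (time / min: target / %, starting material / %): 0.833: 1.9, 96.7; 1.50: 3.7, 94.7; 2.50: 7.3, 91.4; 3.00: 9.1, 90.1
- north (time / min: target / %, starting material / %): 0.833: 1.7, 98.7; 1.50: 1.7, 97.0; 2.50: 3.1, 95.8; 3.00: 3.3, 96.6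

(readings scatter by 0.5 percentage points)

- a reading or a percentage of target counts all its forms, free or not
- "hardly changes" means that all values lie within two and a half points (for a concentration: within two and a half percent of the largest)

- amount of target at the end, in percent of the starting material charged for oak, cedar, birch, maple, alder, in this order
- how that number moves from the first to the last of them (hardly changes / rises, then falls / falls, then rises / falls all the way / rises all the way)

*What does the north-west run show at 3.00 min?* Target stands at 9.1% and starting material is down by 9.90%, so target and lost starting material roughly match, given a scatter of 0.5 percentage points on each reading.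

*And with more second substrate?* At 3.00 min the north run has 3.3%, less than the north-west run by a factor 2.76. Going from 0.23 equiv to 1.9 equiv of second substrate therefore acts as a brake on target.

*What rule do you put on a brake?* My own reckoning assumes that second substrate competes for the catalyst, which the field calls competitive inhibition. With the charges of starting material, reagent and free catalyst held as they stand in these flasks, the rate of target then rolls off like a first-order filter, as one over (one plus x over h), where x is the equivalents of second substrate. The ratio of the two runs gives 0.720. This is the corner charge, the charge of second substrate at which the rate of target drops to half of its unbraked value.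

*That rests on a small reading in the north run. How firm is it?* Not very. The pair at 2.50 min gives 1.00 instead. The corner is therefore known only roughly, but the rule falls with x for either value, so the direction of the row is firmer than its size.

*Your numbers?* I let the north-west run hold its mean rate out to 6.0 min, which is an assumption, and scale by the rule. That gives 18.8% for oak and 9.01% for alder, falling all the way.

*And the forecast?* It says 18% for oak, 12.5% for birch and 8% for alder, and its shape is falls all the way. Its ground is this: “More second substrate clearly slows the reaction”. My oak is higher than its oak and my alder is higher than its alder, but the shape is the same.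

The flask gives 16.5%, 15.5%, 13.9%, 11.9% and 10.0%, and the shape is falls all the way.

    starting material + free catalyst ⇌ catalyst intermediate A (K = 75.0 L mol⁻¹, k = 1800 L mol⁻¹ min⁻¹)
    reagent + catalyst intermediate A → free catalyst + target (k = 69.0 L mol⁻¹ min⁻¹)
    second substrate + free catalyst ⇌ catalyst intermediate B (K = 130 L mol⁻¹, k = 710 L mol⁻¹ min⁻¹)
    reagent + catalyst intermediate B → free catalyst + second product (k = 56.0 L mol⁻¹ min⁻¹)
    free catalyst + target ⇌ idle complex, settled at all times (K = 32.0 L mol⁻¹)

At the end, catalyst intermediate B holds 12.3% of the catalyst in oak and 47.5% in alder, while catalyst intermediate A holds 44.4% in oak and 28.1% in alder. Through the corner charge of 0.720, the value for oak scales to 9.99% for maple and 7.91% for alder; maple stands at 11.9% and alder at 10.0%.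

The runs are calculated for substances that don't exist; noise was put on by code.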